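**Plan**
1. Feature: upper C4 is bonded to ring A (at C4a) and to ring D (at C8'), two phloroglucinol rings that each carry an oxygen ortho to that bond (O1 and O1'). Before ring C exists, C4 can therefore be a prochiral CH bearing two identical 2-hydroxy-4,6-bis(benzyloxy)phenyl groups.
2. Cuts, in retrosynthetic order: the thirteen benzyl ethers and both gallate esters; O1'–C2' (ring F), then C4'–C3' and C4a'–C4' (the three-carbon arm on ring D); O1–C2 (ring C); both aryl–C4 bonds.
3. Forward: double ortho-arylation of an arylpropynal sets up C4 with its two aryl groups, the alkyne becomes a cis-epoxide and ring C closes. The surviving ring D phenol then directs formylation ortho to itself, an arylalkynyl arm is added and turned into a second cis-epoxide, ring F closes, and esterification and hydrogenolysis finish.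
4. Stereochemistry: C3 and C3' come from two catalyst-controlled Jacobsen–Katsuki epoxidations of Z-alkenes, C2 and C2' from inversion when the phenols open the epoxides, and C4 from the choice between the two aryl groups in the ring C closure (spectator aryl trans to O3).

Key step: step 7

Remarks on the chemistry:
- The ethynylarene, the phenol, the dibenzyloxybenzaldehyde and the tribenzyloxybenzoic acid used as starting materials are taken to be catalogue compounds.
- The facial sense of the (S,S)-manganese salen catalyst is assigned by analogy with cis-β-alkylstyrenes (benzylic carbon S).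
- The CIP letter at C4 changes with the substituents on ring D (S with a free ring D phenol, R with its silyl ether or with ring F closed). The geometry, aryl group 4β and trans to O3, is the same throughout.

**Step 1**
Reactants: 1 1-(benzyloxy)-4-ethynylbenzene
Product: 3 3-[4-(benzyloxy)phenyl]prop-2-ynal, via lithium acetylide 2 (not isolated)
Conditions: n-BuLi (1.05 equiv), THF, −78 °C; DMF (2 equiv), −78 → 0 °C; inverse quench into aq KH2PO4/MTBE
Reagents that add atoms: N,N-dimethylformamide, CN(C)C=O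
Why: Formylation of a lithium acetylide with DMF followed by a buffered inverse quench is the standard route to arylpropynals and leaves the benzyl ether untouched.

**Step 2**
Reactants: 3 3-[4-(benzyloxy)phenyl]prop-2-ynal; 4 3,5-bis(benzyloxy)phenol (2.2 equiv)
Product: 8 2,2'-{3-[4-(benzyloxy)phenyl]prop-2-yne-1,1-diyl}bis[3,5-bis(benzyloxy)phenol], via bromomagnesium phenoxide 5 (not isolated), via propargylic carbinol 6 (not isolated), via alkynyl ortho-quinone methide 7 (not isolated)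
Conditions: 4, EtMgBr (2.2 equiv), Et2O, 0 °C → rt; evaporate, toluene; 3 (1.0 equiv), rt → 80 °C; aq NH4Cl
Reagents that add atoms: none
Why: This is the ortho-specific condensation of bromomagnesium phenoxides with aldehydes to 2,2'-alkylidenebisphenols, in which magnesium delivers the aldehyde to the ortho carbon of 5 through a six-membered chelate, the magnesium salt of 6 loses its benzylic oxygen on warming to give 7, and a second phenoxide adds through its ortho carbon to the methide carbon (1,4-addition), the two ortho positions of 4 being equivalent so that only one regioisomer can arise.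

**Step 3**
Reactants: 8 2,2'-{3-[4-(benzyloxy)phenyl]prop-2-yne-1,1-diyl}bis[3,5-bis(benzyloxy)phenol]
Product: 9 bis(tert-butyldimethylsilyl) ether of 8
Conditions: TBSCl (3 equiv), imidazole (6 equiv), DMF, rt → 40 °C
Reagents that add atoms: tert-butyldimethylsilyl chloride, CC(C)(C)[Si](C)(C)Cl
Why: Standard silylation of phenols masks the two oxidation-sensitive phenols for the epoxidation and prevents premature attack on the epoxide.

**Step 4**
Reactants: 9 bis(tert-butyldimethylsilyl) ether of 8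
Product: 10 bis(tert-butyldimethylsilyl) ether of 2,2'-{(2Z)-3-[4-(benzyloxy)phenyl]prop-2-ene-1,1-diyl}bis[3,5-bis(benzyloxy)phenol]
Conditions: H2 (1 atm), Pd/CaCO3 poisoned with Pb(OAc)2 (Lindlar catalyst), quinoline, EtOAc, rt
Reagents that add atoms: none
Why: Lindlar semihydrogenation adds H2 syn to the alkyne and should stop at the Z-alkene, the poisoned catalyst leaving benzyl and aryl silyl ethers intact.

**Step 5**
Reactants: 10 the (Z)-alkene bis(silyl ether)
Product: 11 (2R,3S)-2-{bis[2,4-bis(benzyloxy)-6-(tert-butyldimethylsilyloxy)phenyl]methyl}-3-[4-(benzyloxy)phenyl]oxirane (cis)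
Conditions: chloro[(S,S)-N,N'-bis(3,5-di-tert-butylsalicylidene)cyclohexane-1,2-diaminato]manganese, a (salen)MnCl complex of trivalent manganese (5 mol %), 4-phenylpyridine N-oxide (0.25 equiv), aq NaOCl buffered to pH 11.3, CH2Cl2, 0 °C
Reagents that add atoms: sodium hypochlorite, [Na+].[O-]Cl
Why: Jacobsen–Katsuki epoxidation of a cis-disubstituted aryl alkene transfers oxygen from the oxo-manganese salen complex to one enantioface with retention of the cis geometry, the (S,S)-catalyst being expected to give (S) at the benzylic carbon (future C2) and (R) at future C3, while the basic two-phase medium protects the acid-labile 4-alkoxyaryl epoxide.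

**Step 6**
Reactants: 11 the cis-epoxide bis(silyl ether)
Product: 12 2,2'-{[(2R,3S)-3-[4-(benzyloxy)phenyl]oxiran-2-yl]methylene}bis[3,5-bis(benzyloxy)phenol]
Conditions: n-Bu4NF (2.2 equiv), AcOH (2.2 equiv), THF, −20 → 0 °C; pH 7 work-up, used at once
Reagents that add atoms: none
Why: Fluoride cleaves aryl silyl ethers within minutes, and the acetic acid buffer keeps the liberated phenols protonated so that no phenoxide opens the epoxide in the 5-exo sense; no stereocentre is touched.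

**Step 7**
Reactants: 12 2,2'-{[(2R,3S)-3-[4-(benzyloxy)phenyl]oxiran-2-yl]methylene}bis[3,5-bis(benzyloxy)phenol]
Product: 13 (2R,3R,4S)-5,7-bis(benzyloxy)-2-[4-(benzyloxy)phenyl]-4-[2,4-bis(benzyloxy)-6-hydroxyphenyl]chroman-3-ol (2,3-cis, 3,4-trans; aryl group 4β)
Conditions: PPTS (0.1 equiv), 4 Å MS, CH2Cl2, −20 → 0 °C
Reagents that add atoms: none
Why: Proposed new method: the pyridinium acid hydrogen-bonds to the epoxide oxygen, the C2–O bond benzylic to the 4-benzyloxyphenyl ring lengthens, and one of the two constitutionally identical phenols attacks C2 from the side opposite the departing oxygen, so that O1–C2 forms with inversion while C3 keeps its epoxide configuration (2,3-cis). The closest known reaction is the acid-catalysed, π-activated 6-endo opening of aryl and vinyl epoxides by a single tethered phenol or alcohol; what is new is that the nucleophile is selected from two aryl groups on a prochiral carbon that the neighbouring epoxide makes diastereotopic. Ring C closes in the 6-endo-tet mode (O1, C8a, C4a, C4, C3, C2), preferred over 5-exo attack at C3 because only C2 can take up positive charge and C3 is shielded by the diarylmethyl carbon. C2 is set by backside displacement at the epoxide, and C4 by a chair-like transition state with the C2 aryl group equatorial and the spectator aryl group at C4 pseudoaxial and anti to the oxygen on C3; the alternative places that aryl group pseudoequatorial against the C5 benzyloxy group of the forming ring A, so the 3,4-trans isomer, also the more stable one, should result. The step needs endo regiochemistry, clean inversion and aryl selection, secured respectively by the benzylic activation, by a weak acid in a non-ionising solvent at low temperature, and by this peri interaction.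

**Step 8**
Reactants: 13 the 4β-aryl chroman-3-ol with the free ring D phenol
Product: 14 4,6-bis(benzyloxy)-3-{(2R,3R,4S)-5,7-bis(benzyloxy)-2-[4-(benzyloxy)phenyl]-3-hydroxychroman-4-yl}-2-hydroxybenzaldehyde
Conditions: MgCl2 (3 equiv), Et3N (6 equiv), paraformaldehyde (10 equiv), THF, reflux
Reagents that add atoms: paraformaldehyde (as formaldehyde), C=O
Why: In the magnesium-mediated ortho-formylation (Casnati–Skattebøl reaction) the magnesium phenoxide of ring D directs formaldehyde to the only free position ortho to the phenol (the future C4a') and a second formaldehyde accepts the hydride, while ring A, which has no free phenol, and the secondary alcohol do not react.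

**Step 9**
Reactants: 15 3,4-bis(benzyloxy)benzaldehyde
Product: 16 1,2-bis(benzyloxy)-4-ethynylbenzene
Conditions: dimethyl (1-diazo-2-oxopropyl)phosphonate (1.3 equiv), K2CO3 (2 equiv), MeOH, rt
Reagents that add atoms: dimethyl (1-diazo-2-oxopropyl)phosphonate, COP(=O)(OC)C(=[N+]=[N-])C(C)=O
Why: The Ohira–Bestmann homologation converts an aryl aldehyde into the terminal alkyne under mild basic conditions that benzyl ethers tolerate.

**Step 10**
Reactants: 14 the ring D salicylaldehyde; 16 1,2-bis(benzyloxy)-4-ethynylbenzene (3.5 equiv)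
Product: 18 (2R,3R,4S)-5,7-bis(benzyloxy)-2-[4-(benzyloxy)phenyl]-4-{4,6-bis(benzyloxy)-3-[3-(3,4-bis(benzyloxy)phenyl)-1-hydroxyprop-2-yn-1-yl]-2-hydroxyphenyl}chroman-3-ol (both carbinol epimers), via lithium acetylide 17 (not isolated)
Conditions: 16, n-BuLi (3.3 equiv), THF, −78 °C; then 14, −78 → 0 °C; aq NH4Cl
Reagents that add atoms: none
Why: Excess lithium acetylide first deprotonates the phenol and the secondary alcohol and then adds to the aldehyde (1,2-addition), as is usual for salicylaldehydes, and the new carbinol centre is removed in the next step.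

**Step 11**
Reactants: 18 the propargylic carbinol
Product: 19 (2R,3R,4S)-5,7-bis(benzyloxy)-2-[4-(benzyloxy)phenyl]-4-{4,6-bis(benzyloxy)-3-[3-(3,4-bis(benzyloxy)phenyl)prop-2-yn-1-yl]-2-hydroxyphenyl}chroman-3-ol
Conditions: Et3SiH (3 equiv), TFA (3 equiv), CH2Cl2, −40 → −20 °C; aq NaHCO3
Reagents that add atoms: none
Why: In this ionic hydrogenation the carbinol, benzylic to a ring with three oxygen donors ortho and para, ionises with TFA at low temperature and triethylsilane delivers hydride to the benzylic carbon, which restores the arene and should leave the alkyne, the benzyl ethers, the C2 aryl ether and the C4–aryl bond intact.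

**Step 12**
Reactants: 19 the propargyl phenol
Product: 20 (2R,3R,4R)-5,7-bis(benzyloxy)-2-[4-(benzyloxy)phenyl]-4-{4,6-bis(benzyloxy)-3-[3-(3,4-bis(benzyloxy)phenyl)prop-2-yn-1-yl]-2-(tert-butyldimethylsilyloxy)phenyl}chroman-3-ol
Conditions: TBSCl (1.5 equiv), imidazole (3 equiv), DMF, rt → 40 °C
Reagents that add atoms: tert-butyldimethylsilyl chloride, CC(C)(C)[Si](C)(C)Cl
Why: Phenols are silylated far faster than the hindered axial C3 hydroxyl, so only the ring D phenol is masked for the second epoxidation.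

**Step 13**
Reactants: 20 the silylated alkyne
Product: 21 (2R,3R,4R)-5,7-bis(benzyloxy)-2-[4-(benzyloxy)phenyl]-4-{4,6-bis(benzyloxy)-3-[(2Z)-3-(3,4-bis(benzyloxy)phenyl)prop-2-en-1-yl]-2-(tert-butyldimethylsilyloxy)phenyl}chroman-3-ol
Conditions: H2 (1 atm), Pd/CaCO3 poisoned with Pb(OAc)2 (Lindlar catalyst), quinoline, EtOAc, rt
Reagents that add atoms: none
Why: Lindlar semihydrogenation by syn addition of H2 gives the Z-alkene without touching benzyl or silyl ethers.

**Step 14**
Reactants: 21 the (Z)-alkene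
Product: 22 (2R,3R,4R)-5,7-bis(benzyloxy)-2-[4-(benzyloxy)phenyl]-4-{4,6-bis(benzyloxy)-3-{[(2R,3S)-3-(3,4-bis(benzyloxy)phenyl)oxiran-2-yl]methyl}-2-(tert-butyldimethylsilyloxy)phenyl}chroman-3-ol (cis-epoxide)
Conditions: chloro[(S,S)-N,N'-bis(3,5-di-tert-butylsalicylidene)cyclohexane-1,2-diaminato]manganese (5 mol %), 4-phenylpyridine N-oxide (0.25 equiv), aq NaOCl buffered to pH 11.3, CH2Cl2, 0 °C
Reagents that add atoms: sodium hypochlorite, [Na+].[O-]Cl
Why: This second Jacobsen–Katsuki epoxidation acts on a cis-β-alkylstyrene, the substrate class the catalyst suits best, and under catalyst control the (S,S)-complex should again give (S) at the benzylic carbon (future C2') and (R) at future C3', the remote centres of the upper unit having little influence.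

**Step 15**
Reactants: 22 the silylated cis-epoxide
Product: 23 (2R,3R,4S)-5,7-bis(benzyloxy)-2-[4-(benzyloxy)phenyl]-4-{4,6-bis(benzyloxy)-3-{[(2R,3S)-3-(3,4-bis(benzyloxy)phenyl)oxiran-2-yl]methyl}-2-hydroxyphenyl}chroman-3-ol
Conditions: n-Bu4NF (1.2 equiv), AcOH (1.2 equiv), THF, −20 → 0 °C; pH 7 work-up, used at once
Reagents that add atoms: none
Why: Buffered fluoride removes the aryl silyl ether and leaves the phenol protonated, so the epoxide is not opened by a phenoxide in the exo sense.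

**Step 16**
Reactants: 23 the ring D phenol cis-epoxide
Product: 24 (2R,3R,4R)-5,7-bis(benzyloxy)-2-[4-(benzyloxy)phenyl]-4-{(2R,3R)-5,7-bis(benzyloxy)-2-[3,4-bis(benzyloxy)phenyl]-3-hydroxychroman-8-yl}chroman-3-ol (benzylated epiafzelechin-(4β→8)-epicatechin)
Conditions: PPTS (0.1 equiv), CH2Cl2, 0 °C
Reagents that add atoms: none
Why: The acid-catalysed 6-endo-tet opening of an aryl-activated cis-epoxide by a tethered phenol, a known π-activated endo cyclisation, forms O1'–C2' with inversion and so gives the 2,3-cis (2R,3R) ring F.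

**Step 17**
Reactants: 24 the benzylated dimer diol; 25 3,4,5-tris(benzyloxy)benzoic acid (4 equiv)
Product: 26 (2R,3R,4R)-5,7-bis(benzyloxy)-2-[4-(benzyloxy)phenyl]-4-{(2R,3R)-5,7-bis(benzyloxy)-2-[3,4-bis(benzyloxy)phenyl]-3-[3,4,5-tris(benzyloxy)benzoyloxy]chroman-8-yl}chroman-3-yl 3,4,5-tris(benzyloxy)benzoate
Conditions: DCC (4 equiv), DMAP (1 equiv), CH2Cl2, rt → 40 °C
Reagents that add atoms: none
Why: Steglich esterification acylates both axial secondary alcohols, the established way to galloylate benzylated epi-configured flavan-3-ols and their dimers, and touches no stereocentre.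

**Step 18**
Reactants: 26 the perbenzylated digallate
Product: 27 (2R,3R,4R)-5,7-dihydroxy-2-(4-hydroxyphenyl)-4-[(2R,3R)-2-(3,4-dihydroxyphenyl)-5,7-dihydroxy-3-(3,4,5-trihydroxybenzoyloxy)chroman-8-yl]chroman-3-yl 3,4,5-trihydroxybenzoate (epiafzelechin 3-O-gallate-(4β→8)-epicatechin 3-O-gallate)
Conditions: H2 (1 atm), Pd(OH)2 on carbon, THF/MeOH/H2O, rt; filtration, lyophilisation
Reagents that add atoms: none
Why: Hydrogenolysis over Pd(OH)2 on carbon should cleave all thirteen benzyl ethers while the benzoate esters and the benzylic C–O and C–C bonds at C2, C2' and C4 survive the neutral conditions customary for procyanidin gallates.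

**Compound list**
1 | 1-(benzyloxy)-4-ethynylbenzene | C#Cc1ccc(OCc2ccccc2)cc1 | starting material
2 | lithium [4-(benzyloxy)phenyl]acetylide | [Li]C#Cc1ccc(OCc2ccccc2)cc1 | intermediate (not isolated)
3 | 3-[4-(benzyloxy)phenyl]prop-2-ynal | O=CC#Cc1ccc(OCc2ccccc2)cc1 | intermediate
4 | 3,5-bis(benzyloxy)phenol | Oc1cc(OCc2ccccc2)cc(OCc2ccccc2)c1 | starting material
5 | bromomagnesium 3,5-bis(benzyloxy)phenoxide | Br[Mg]Oc1cc(OCc2ccccc2)cc(OCc2ccccc2)c1 | intermediate (not isolated)
6 | 3,5-bis(benzyloxy)-2-{3-[4-(benzyloxy)phenyl]-1-hydroxyprop-2-yn-1-yl}phenol (racemic carbinol, present as its magnesium salt) | Oc1cc(OCc2ccccc2)cc(OCc2ccccc2)c1C(O)C#Cc1ccc(OCc2ccccc2)cc1 | intermediate (not isolated)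
7 | 3,5-bis(benzyloxy)-6-{3-[4-(benzyloxy)phenyl]prop-2-yn-1-ylidene}cyclohexa-2,4-dien-1-one | O=C1C=C(OCc2ccccc2)C=C(OCc2ccccc2)C1=CC#Cc1ccc(OCc2ccccc2)cc1 | intermediate (not isolated)
8 | 2,2'-{3-[4-(benzyloxy)phenyl]prop-2-yne-1,1-diyl}bis[3,5-bis(benzyloxy)phenol] | Oc1cc(OCc2ccccc2)cc(OCc2ccccc2)c1C(C#Cc1ccc(OCc2ccccc2)cc1)c1c(O)cc(OCc2ccccc2)cc1OCc1ccccc1 | intermediate
9 | bis(tert-butyldimethylsilyl) ether of 8 | CC(C)(C)[Si](C)(C)Oc1cc(OCc2ccccc2)cc(OCc2ccccc2)c1C(C#Cc1ccc(OCc2ccccc2)cc1)c1c(O[Si](C)(C)C(C)(C)C)cc(OCc2ccccc2)cc1OCc1ccccc1 | intermediate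
10 | bis(tert-butyldimethylsilyl) ether of 2,2'-{(2Z)-3-[4-(benzyloxy)phenyl]prop-2-ene-1,1-diyl}bis[3,5-bis(benzyloxy)phenol] | CC(C)(C)[Si](C)(C)Oc1cc(OCc2ccccc2)cc(OCc2ccccc2)c1C(/C=C\c1ccc(OCc2ccccc2)cc1)c1c(O[Si](C)(C)C(C)(C)C)cc(OCc2ccccc2)cc1OCc1ccccc1 | intermediate
11 | (2R,3S)-2-{bis[2,4-bis(benzyloxy)-6-(tert-butyldimethylsilyloxy)phenyl]methyl}-3-[4-(benzyloxy)phenyl]oxirane | CC(C)(C)[Si](C)(C)Oc1cc(OCc2ccccc2)cc(OCc2ccccc2)c1C(c1c(O[Si](C)(C)C(C)(C)C)cc(OCc2ccccc2)cc1OCc1ccccc1)[C@H]1O[C@H]1c1ccc(OCc2ccccc2)cc1 | intermediate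
12 | 2,2'-{[(2R,3S)-3-[4-(benzyloxy)phenyl]oxiran-2-yl]methylene}bis[3,5-bis(benzyloxy)phenol] | Oc1cc(OCc2ccccc2)cc(OCc2ccccc2)c1C(c1c(O)cc(OCc2ccccc2)cc1OCc1ccccc1)[C@H]1O[C@H]1c1ccc(OCc2ccccc2)cc1 | intermediate
13 | (2R,3R,4S)-5,7-bis(benzyloxy)-2-[4-(benzyloxy)phenyl]-4-[2,4-bis(benzyloxy)-6-hydroxyphenyl]chroman-3-ol | O[C@@H]1[C@@H](c2c(OCc3ccccc3)cc(OCc3ccccc3)cc2O)c2c(OCc3ccccc3)cc(OCc3ccccc3)cc2O[C@@H]1c1ccc(OCc2ccccc2)cc1 | intermediate
14 | 4,6-bis(benzyloxy)-3-{(2R,3R,4S)-5,7-bis(benzyloxy)-2-[4-(benzyloxy)phenyl]-3-hydroxychroman-4-yl}-2-hydroxybenzaldehyde | O[C@@H]1[C@@H](c2c(OCc3ccccc3)cc(OCc3ccccc3)c(C=O)c2O)c2c(OCc3ccccc3)cc(OCc3ccccc3)cc2O[C@@H]1c1ccc(OCc2ccccc2)cc1 | intermediate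
15 | 3,4-bis(benzyloxy)benzaldehyde | O=Cc1ccc(OCc2ccccc2)c(OCc2ccccc2)c1 | starting material
16 | 1,2-bis(benzyloxy)-4-ethynylbenzene | C#Cc1ccc(OCc2ccccc2)c(OCc2ccccc2)c1 | intermediate
17 | lithium [3,4-bis(benzyloxy)phenyl]acetylide | [Li]C#Cc1ccc(OCc2ccccc2)c(OCc2ccccc2)c1 | intermediate (not isolated)
18 | (2R,3R,4S)-5,7-bis(benzyloxy)-2-[4-(benzyloxy)phenyl]-4-{4,6-bis(benzyloxy)-3-[3-(3,4-bis(benzyloxy)phenyl)-1-hydroxyprop-2-yn-1-yl]-2-hydroxyphenyl}chroman-3-ol (carbinol epimers) | O[C@@H]1[C@@H](c2c(OCc3ccccc3)cc(OCc3ccccc3)c(C(O)C#Cc3ccc(OCc4ccccc4)c(OCc4ccccc4)c3)c2O)c2c(OCc3ccccc3)cc(OCc3ccccc3)cc2O[C@@H]1c1ccc(OCc2ccccc2)cc1 | intermediate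
19 | (2R,3R,4S)-5,7-bis(benzyloxy)-2-[4-(benzyloxy)phenyl]-4-{4,6-bis(benzyloxy)-3-[3-(3,4-bis(benzyloxy)phenyl)prop-2-yn-1-yl]-2-hydroxyphenyl}chroman-3-ol | O[C@@H]1[C@@H](c2c(OCc3ccccc3)cc(OCc3ccccc3)c(CC#Cc3ccc(OCc4ccccc4)c(OCc4ccccc4)c3)c2O)c2c(OCc3ccccc3)cc(OCc3ccccc3)cc2O[C@@H]1c1ccc(OCc2ccccc2)cc1 | intermediate
20 | (2R,3R,4R)-5,7-bis(benzyloxy)-2-[4-(benzyloxy)phenyl]-4-{4,6-bis(benzyloxy)-3-[3-(3,4-bis(benzyloxy)phenyl)prop-2-yn-1-yl]-2-(tert-butyldimethylsilyloxy)phenyl}chroman-3-ol | O[C@@H]1[C@@H](c2c(OCc3ccccc3)cc(OCc3ccccc3)c(CC#Cc3ccc(OCc4ccccc4)c(OCc4ccccc4)c3)c2O[Si](C)(C)C(C)(C)C)c2c(OCc3ccccc3)cc(OCc3ccccc3)cc2O[C@@H]1c1ccc(OCc2ccccc2)cc1 | intermediate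
21 | (2R,3R,4R)-5,7-bis(benzyloxy)-2-[4-(benzyloxy)phenyl]-4-{4,6-bis(benzyloxy)-3-[(2Z)-3-(3,4-bis(benzyloxy)phenyl)prop-2-en-1-yl]-2-(tert-butyldimethylsilyloxy)phenyl}chroman-3-ol | O[C@@H]1[C@@H](c2c(OCc3ccccc3)cc(OCc3ccccc3)c(C/C=C\c3ccc(OCc4ccccc4)c(OCc4ccccc4)c3)c2O[Si](C)(C)C(C)(C)C)c2c(OCc3ccccc3)cc(OCc3ccccc3)cc2O[C@@H]1c1ccc(OCc2ccccc2)cc1 | intermediate
22 | (2R,3R,4R)-5,7-bis(benzyloxy)-2-[4-(benzyloxy)phenyl]-4-{4,6-bis(benzyloxy)-3-{[(2R,3S)-3-(3,4-bis(benzyloxy)phenyl)oxiran-2-yl]methyl}-2-(tert-butyldimethylsilyloxy)phenyl}chroman-3-ol | O[C@@H]1[C@@H](c2c(OCc3ccccc3)cc(OCc3ccccc3)c(C[C@H]5O[C@H]5c3ccc(OCc4ccccc4)c(OCc4ccccc4)c3)c2O[Si](C)(C)C(C)(C)C)c2c(OCc3ccccc3)cc(OCc3ccccc3)cc2O[C@@H]1c1ccc(OCc2ccccc2)cc1 | intermediate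
23 | (2R,3R,4S)-5,7-bis(benzyloxy)-2-[4-(benzyloxy)phenyl]-4-{4,6-bis(benzyloxy)-3-{[(2R,3S)-3-(3,4-bis(benzyloxy)phenyl)oxiran-2-yl]methyl}-2-hydroxyphenyl}chroman-3-ol | O[C@@H]1[C@@H](c2c(OCc3ccccc3)cc(OCc3ccccc3)c(C[C@H]5O[C@H]5c3ccc(OCc4ccccc4)c(OCc4ccccc4)c3)c2O)c2c(OCc3ccccc3)cc(OCc3ccccc3)cc2O[C@@H]1c1ccc(OCc2ccccc2)cc1 | intermediate
24 | (2R,3R,4R)-5,7-bis(benzyloxy)-2-[4-(benzyloxy)phenyl]-4-{(2R,3R)-5,7-bis(benzyloxy)-2-[3,4-bis(benzyloxy)phenyl]-3-hydroxychroman-8-yl}chroman-3-ol | O[C@@H]1[C@@H](c2c(OCc3ccccc3)cc(OCc3ccccc3)c3c2O[C@H](c2ccc(OCc4ccccc4)c(OCc4ccccc4)c2)[C@H](O)C3)c2c(OCc3ccccc3)cc(OCc3ccccc3)cc2O[C@@H]1c1ccc(OCc2ccccc2)cc1 | intermediate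
25 | 3,4,5-tris(benzyloxy)benzoic acid | OC(=O)c1cc(OCc2ccccc2)c(OCc2ccccc2)c(OCc2ccccc2)c1 | starting material
26 | (2R,3R,4R)-5,7-bis(benzyloxy)-2-[4-(benzyloxy)phenyl]-4-{(2R,3R)-5,7-bis(benzyloxy)-2-[3,4-bis(benzyloxy)phenyl]-3-[3,4,5-tris(benzyloxy)benzoyloxy]chroman-8-yl}chroman-3-yl 3,4,5-tris(benzyloxy)benzoate | O=C(O[C@@H]1[C@@H](c2c(OCc4ccccc4)cc(OCc4ccccc4)c3c2O[C@H](c2ccc(OCc4ccccc4)c(OCc4ccccc4)c2)[C@H](OC(=O)c2cc(OCc4ccccc4)c(OCc4ccccc4)c(OCc4ccccc4)c2)C3)c2c(OCc4ccccc4)cc(OCc4ccccc4)cc2O[C@@H]1c1ccc(OCc2ccccc2)cc1)c1cc(OCc2ccccc2)c(OCc2ccccc2)c(OCc2ccccc2)c1 | intermediate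
27 | epiafzelechin 3-O-gallate-(4β→8)-epicatechin 3-O-gallate, (2R,3R,4R) upper unit and (2R,3R) lower unit | O=C(O[C@@H]1[C@@H](c2c(O)cc(O)c3c2O[C@H](c2ccc(O)c(O)c2)[C@H](OC(=O)c2cc(O)c(O)c(O)c2)C3)c2c(O)cc(O)cc2O[C@@H]1c1ccc(O)cc1)c1cc(O)c(O)c(O)c1 | target

**Totals**
Total step count: 18.
Longest linear sequence: 17 steps (steps 1 to 8 and 10 to 18, from 1).

**Steps most likely to fail**

1. Step 7. The two aryl groups may be discriminated poorly, giving the C4 epimer; ionisation at C2 may erode the cis relationship; some exo opening at C3 may occur.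
Fallback: it sets out from 12 and returns to 13. The cyclisation is run as in step 7, and the 3,4-cis epimer that accompanies 13, (2R,3R,4R)-5,7-bis(benzyloxy)-2-[4-(benzyloxy)phenyl]-4-[2,4-bis(benzyloxy)-6-hydroxyphenyl]chroman-3-ol F1, is not separated. The crude mixture is stirred with 4 (5 equiv) and BF3·OEt2 (0.3 equiv) in CH2Cl2 at −30 °C. Ipso-protonation of the phenolic aryl group and heterolysis of the C4–aryl bond give the flavan-4-yl cation, and 4 recaptures it through the carbon ortho to its hydroxyl, on the face away from O3. This is the course established for arylation of 2,3-cis flavan-4-yl cations and for acid-catalysed exchange of the lower unit of proanthocyanidins against phloroglucinol-type phenols. The expelled aryl group is 4 itself, and the 3,4-trans product 13 should accumulate.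

2. Step 5. Oxygen transfer to the very hindered cis-alkene may be slow or poorly face-selective, the radical pathway may leak to the trans-epoxide, and the product may open during work-up. Step 14 uses the same catalyst on an unhindered cis-β-alkylstyrene and is less exposed.
Fallback: it sets out from 10 and returns to 13. Epoxidation of 10 with dimethyldioxirane (acetone, 0 °C) is stereospecific and gives the racemic cis-epoxide, that is 11 together with its enantiomer (2S,3R)-2-{bis[2,4-bis(benzyloxy)-6-(tert-butyldimethylsilyloxy)phenyl]methyl}-3-[4-(benzyloxy)phenyl]oxirane F2. Steps 6 and 7 are run on the racemate. They give 12 with its enantiomer 2,2'-{[(2S,3R)-3-[4-(benzyloxy)phenyl]oxiran-2-yl]methylene}bis[3,5-bis(benzyloxy)phenol] F3, and then 13 with its enantiomer (2S,3S,4R)-5,7-bis(benzyloxy)-2-[4-(benzyloxy)phenyl]-4-[2,4-bis(benzyloxy)-6-hydroxyphenyl]chroman-3-ol F4. The two chromanols are separated by preparative HPLC on a cellulose tris(3,5-dimethylphenylcarbamate) phase, and 13 goes on to step 8.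

3. Step 2. The phenoxide may add in conjugate fashion to the ynal, the second phenoxide may attack the alkyne terminus of the quinone methide (allene formation), or the second arylation may stay incomplete.
Fallback: it sets out from 4 and 1 and returns to 8. Magnesium-mediated ortho-formylation of 4 (MgCl2, Et3N, paraformaldehyde, THF, reflux) gives 2,4-bis(benzyloxy)-6-hydroxybenzaldehyde F5. Addition of acetylide 2 (2.2 equiv, THF, −78 → 0 °C) gives carbinol 6, this time isolated. Heating 6 with phenoxide 5 in toluene at 80 °C takes it through quinone methide 7 to 8. The ynal is avoided and each aryl–carbon bond is made in a separate operation of fixed regiochemistry.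

**Further compounds**
F1 | step 7 | (2R,3R,4R)-5,7-bis(benzyloxy)-2-[4-(benzyloxy)phenyl]-4-[2,4-bis(benzyloxy)-6-hydroxyphenyl]chroman-3-ol (C4 epimer of 13) | O[C@@H]1[C@H](c2c(OCc3ccccc3)cc(OCc3ccccc3)cc2O)c2c(OCc3ccccc3)cc(OCc3ccccc3)cc2O[C@@H]1c1ccc(OCc2ccccc2)cc1
F2 | step 5 | (2S,3R)-2-{bis[2,4-bis(benzyloxy)-6-(tert-butyldimethylsilyloxy)phenyl]methyl}-3-[4-(benzyloxy)phenyl]oxirane (enantiomer of 11) | CC(C)(C)[Si](C)(C)Oc1cc(OCc2ccccc2)cc(OCc2ccccc2)c1C(c1c(O[Si](C)(C)C(C)(C)C)cc(OCc2ccccc2)cc1OCc1ccccc1)[C@@H]1O[C@@H]1c1ccc(OCc2ccccc2)cc1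
F3 | step 5 | 2,2'-{[(2S,3R)-3-[4-(benzyloxy)phenyl]oxiran-2-yl]methylene}bis[3,5-bis(benzyloxy)phenol] (enantiomer of 12) | Oc1cc(OCc2ccccc2)cc(OCc2ccccc2)c1C(c1c(O)cc(OCc2ccccc2)cc1OCc1ccccc1)[C@@H]1O[C@@H]1c1ccc(OCc2ccccc2)cc1
F4 | step 5 | (2S,3S,4R)-5,7-bis(benzyloxy)-2-[4-(benzyloxy)phenyl]-4-[2,4-bis(benzyloxy)-6-hydroxyphenyl]chroman-3-ol (enantiomer of 13) | O[C@H]1[C@H](c2c(OCc3ccccc3)cc(OCc3ccccc3)cc2O)c2c(OCc3ccccc3)cc(OCc3ccccc3)cc2O[C@H]1c1ccc(OCc2ccccc2)cc1
F5 | step 2 | 2,4-bis(benzyloxy)-6-hydroxybenzaldehyde | O=Cc1c(O)cc(OCc2ccccc2)cc1OCc1ccccc1
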